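Numbering used below: ester carbon C1, cyclopropane C5–C6 with its CH2, methyl-bearing C7, diene C8=C9–C10=C11 (methyl on C11), chain C12–C16 (methyl on C15), alkyne C17≡C18–Br.
Retrosynthesis, in order: C18–Br back to C18–SiMe3; C11–CH3; then C11–C12, which divides the target into a cyclopropyl 1,1-dichlorodiene (C1–C11) and a primary alkylzinc (C12–C18); further back C9=C10 (cross-metathesis), C7–CH3 (SN2'), C7=C8 (Wittig), the cyclopropane CH2 and C5=C6 (cross-metathesis).
Enabling feature: C11 is the only fully substituted alkene carbon, it ends the C8=C9–C10=C11 diene and both of its substituents are carbon groups, so it can be the CCl2 carbon of a dichlorodiene made from a C10 aldehyde; the diene chain on C10 makes the two C–Cl bonds unequal, the C12 chain enters trans to C9, and methyl then replaces the second chlorine with retention.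
Forward order: methyl hex-5-enoate → (E)-allylic alcohol → cyclopropane (the only ring, closed in step 2) → allyl bromide → C7 methyl → enal → dichlorodiene; (S)-citronellal → alkyne → silyl alkynyl bromide; union at C11–C12, methylation, bromodesilylation.
Stereochemistry: C5 and C6 from ligand-controlled Charette cyclopropanation of the (E)-alkene, C7 from ligand-controlled copper-catalysed SN2' methylation, C15 from (S)-citronellal, C8=C9 from (E)-selective cross-metathesis, C10=C11 from the trans-selective coupling followed by stereoretentive methylation.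

Key step: step 14

Assumption: the copper/Taniaphos catalyst is taken to show with the γ-cyclopropyl allyl bromide 7 the same facial sense as with γ-aryl and γ-alkyl allyl bromides, and (S,S)-Taniaphos is written on that basis to make C7 R; if a first run showed the opposite sense, the mirror-image ligand would be used.

Step 1
Reactants: 1 methyl hex-5-enoate
Product: 2 methyl (5E)-7-hydroxyhept-5-enoate
Conditions: (Z)-but-2-ene-1,4-diol (3 equiv), second-generation Hoveyda–Grubbs catalyst (2 mol %), CH2Cl2, 40 °C
Reagents that add atoms: (Z)-but-2-ene-1,4-diol, OC/C=C\CO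
Why: Olefin cross-metathesis between an unhindered terminal alkene and an excess of the symmetrical allylic diol should give the thermodynamically preferred (E)-allylic alcohol, and the ester is inert to the ruthenium carbene.

Step 2
Reactants: 2 methyl (5E)-7-hydroxyhept-5-enoate
Product: 3 methyl 4-[(1R,2R)-2-(hydroxymethyl)cyclopropyl]butanoate
Conditions: Zn(CH2I)2·DME (from Et2Zn, CH2I2 and DME; 2.2 equiv), (4S,5S)-2-butyl-N,N,N',N'-tetramethyl-1,3,2-dioxaborolane-4,5-dicarboxamide (1.2 equiv), CH2Cl2, −10 °C → rt
Reagents that add atoms: diiodomethane, ICI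
Why: Charette asymmetric Simmons–Smith cyclopropanation, in which the zinc alkoxide of 2 binds the chiral dioxaborolane and the zinc carbenoid is delivered to one alkene face, so that the (4S,5S) ligand should set both ring stereocentres as R while the (E) geometry is carried stereospecifically into the trans ring.

Step 3
Reactants: 3 methyl 4-[(1R,2R)-2-(hydroxymethyl)cyclopropyl]butanoate
Product: 4 methyl 4-[(1R,2R)-2-formylcyclopropyl]butanoate
Conditions: PhI(OAc)2 (1.1 equiv), TEMPO (10 mol %), CH2Cl2, rt
Reagents that add atoms: none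
Why: Oxoammonium (TEMPO) oxidation of a primary alcohol stops at the aldehyde under nearly neutral conditions, which neither open the cyclopropane nor epimerise the ring carbon next to the formyl group.

Step 4
Reactants: 4 methyl 4-[(1R,2R)-2-formylcyclopropyl]butanoate
Product: 5 methyl 4-[(1R,2R)-2-[(1E)-3-oxoprop-1-en-1-yl]cyclopropyl]butanoate
Conditions: (triphenylphosphoranylidene)acetaldehyde (1.3 equiv), toluene, 80 °C
Reagents that add atoms: (triphenylphosphoranylidene)acetaldehyde, O=CC=P(c1ccccc1)(c1ccccc1)c1ccccc1
Why: Wittig olefination with a stabilised formyl ylide should give the (E)-enal and does not touch the methyl ester.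

Step 5
Reactants: 5 methyl 4-[(1R,2R)-2-[(1E)-3-oxoprop-1-en-1-yl]cyclopropyl]butanoate
Product: 6 methyl 4-[(1R,2R)-2-[(1E)-3-hydroxyprop-1-en-1-yl]cyclopropyl]butanoate
Conditions: NaBH4, CeCl3·7H2O, MeOH, −40 → 0 °C
Reagents that add atoms: none
Why: Luche reduction delivers hydride 1,2 to the enal much faster than NaBH4 attacks a methyl ester, so only the allylic alcohol should form.

Step 6
Reactants: 6 methyl 4-[(1R,2R)-2-[(1E)-3-hydroxyprop-1-en-1-yl]cyclopropyl]butanoate
Product: 7 methyl 4-[(1R,2R)-2-[(1E)-3-bromoprop-1-en-1-yl]cyclopropyl]butanoate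
Conditions: CBr4, PPh3, CH2Cl2, −20 °C; used at once
Reagents that add atoms: tetrabromomethane, BrC(Br)(Br)Br
Why: Appel bromination replaces the primary allylic hydroxyl by SN2 attack of bromide on the alkoxyphosphonium ion under neutral conditions, which should keep the (E)-alkene and the acid-sensitive vinylcyclopropane intact.

Step 7
Reactants: 7 methyl 4-[(1R,2R)-2-[(1E)-3-bromoprop-1-en-1-yl]cyclopropyl]butanoate
Product: 8 methyl 4-[(1R,2R)-2-[(2R)-but-3-en-2-yl]cyclopropyl]butanoate
Conditions: MeMgBr (1.2 equiv), CuBr·SMe2 (3 mol %), (S,S)-Taniaphos (3.3 mol %), CH2Cl2, −78 °C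
Reagents that add atoms: methylmagnesium bromide, C[Mg]Br
Why: Copper-catalysed asymmetric allylic alkylation, in which the chiral methylcopper species (monovalent copper) adds SN2' at the γ-carbon to give the branched terminal alkene, the ligand fixing the new C7 stereocentre as R by catalyst control, while at −78 °C the Grignard reagent should not reach the ester.

Step 8
Reactants: 8 methyl 4-[(1R,2R)-2-[(2R)-but-3-en-2-yl]cyclopropyl]butanoate
Product: 9 methyl 4-[(1R,2R)-2-[(2R,3E)-5-oxopent-3-en-2-yl]cyclopropyl]butanoate
Conditions: (E)-but-2-enal (5 equiv), second-generation Hoveyda–Grubbs catalyst (5 mol %), CH2Cl2, 40 °C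
Reagents that add atoms: (E)-but-2-enal, C/C=C/C=O
Why: Cross-metathesis of the only alkene in 8 with an electron-poor enal that homodimerises slowly should give the (E)-enal with loss of propene, without touching the stereocentres.

Step 9
Reactants: 9 methyl 4-[(1R,2R)-2-[(2R,3E)-5-oxopent-3-en-2-yl]cyclopropyl]butanoate
Product: 10 methyl 4-[(1R,2R)-2-[(2R,3E)-6,6-dichlorohexa-3,5-dien-2-yl]cyclopropyl]butanoate
Conditions: PPh3 (3 equiv), BrCCl3 (1.5 equiv), MeCN, 0 °C → rt
Reagents that add atoms: bromotrichloromethane, ClC(Cl)(Cl)Br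
Why: Dichloromethylenation (Wittig reaction of Ph3P=CCl2 made in the flask) converts the aldehyde into the 1,1-dichloroalkene without added base, so the γ-stereocentre C7 and the ester should survive.

Step 10
Reactants: 11 (S)-citronellal, (3S)-3,7-dimethyloct-6-enal
Product: 12 (4S)-4,8-dimethylnon-7-en-1-yne
Conditions: dimethyl (1-diazo-2-oxopropyl)phosphonate (1.3 equiv), K2CO3 (2 equiv), MeOH, 0 °C → rt
Reagents that add atoms: dimethyl (1-diazo-2-oxopropyl)phosphonate, COP(=O)(OC)C(=[N+]=[N-])C(C)=O
Why: Seyferth–Gilbert homologation with the Ohira–Bestmann reagent turns the aldehyde into the terminal alkyne, and the stereocentre, being β to the carbonyl group, cannot epimerise.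

Step 11
Reactants: 12 (4S)-4,8-dimethylnon-7-en-1-yne
Product: 13 trimethyl[(4S)-4,8-dimethylnon-7-en-1-yn-1-yl]silane
Conditions: n-BuLi, THF, −78 °C; then Me3SiCl, −78 °C → rt
Reagents that add atoms: chlorotrimethylsilane, C[Si](C)(C)Cl
Why: Deprotonation of the acidic alkyne C–H and C-silylation masks it for the zinc and palladium steps and prepares the final bromodesilylation.

Step 12
Reactants: 13 trimethyl[(4S)-4,8-dimethylnon-7-en-1-yn-1-yl]silane
Product: 14 (4S)-4-methyl-7-(trimethylsilyl)hept-6-yn-1-ol
Conditions: O3, CH2Cl2/MeOH, −78 °C, stopped when the alkene is consumed; then NaBH4, −78 °C → rt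
Reagents that add atoms: ozone, [O-][O+]=O
Why: Ozonolysis with reductive work-up cleaves the electron-rich trisubstituted alkene far faster than ozone attacks the silyl alkyne, and NaBH4 reduces the ozonide directly to the primary alcohol.

Step 13
Reactants: 14 (4S)-4-methyl-7-(trimethylsilyl)hept-6-yn-1-ol
Product: 15 [(4S)-7-bromo-4-methylhept-1-yn-1-yl]trimethylsilane
Conditions: CBr4, PPh3, CH2Cl2, 0 °C
Reagents that add atoms: tetrabromomethane, BrC(Br)(Br)Br
Why: Appel reaction, an SN2 displacement of the alkoxyphosphonium ion by bromide at the primary carbon, leaves the silyl alkyne and the remote stereocentre untouched.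

Step 14
Reactants: 10 methyl 4-[(1R,2R)-2-[(2R,3E)-6,6-dichlorohexa-3,5-dien-2-yl]cyclopropyl]butanoate; 15 [(4S)-7-bromo-4-methylhept-1-yn-1-yl]trimethylsilane
Product: 17 methyl 4-[(1R,2R)-2-[(2R,3E,5Z,10S)-6-chloro-10-methyl-13-(trimethylsilyl)trideca-3,5-dien-12-yn-2-yl]cyclopropyl]butanoate, via alkylzinc bromide 16 (not isolated)
Conditions: 15 (1.5 equiv), Zn dust (iodine-activated), DMA, 70 °C; then 10, PdCl2(DPEphos) (5 mol %), THF, 23 °C
Reagents that add atoms: none
Why: Negishi cross-coupling in its trans-selective geminal-dihalide form: zerovalent palladium carrying the wide-bite-angle DPEphos ligand inserts into the C–Cl bond of 10 that lies trans to the C8=C9 chain (the cis C–Cl bond is shielded by C9–H and the diene), the primary alkylzinc bromide 16 transmetalates, and reductive elimination forms the C11–C12 bond with retention. The closest known reaction type is the palladium-catalysed trans-selective monoalkylation of 1,1-dichloro-1-alkenes with alkylzinc halides. No ring is closed and no stereocentre is created; the element fixed here is the C10=C11 geometry, controlled by the substituent already on C10, so that the new chain stands trans to C9 and the remaining chlorine cis (5Z in 17). The step needs site selectivity between the two chlorines, single rather than double substitution and freedom from β-hydride elimination; the first comes from the steric difference between the two C–Cl bonds, the second from the fact that 17 is an unactivated, more hindered alkenyl chloride that this catalyst should not activate at 23 °C, the third from the chelating diphosphine. The methyl ester, the silyl alkyne, the cyclopropane and the three stereocentres are inert to the organozinc reagent and to the catalyst.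

Step 15
Reactants: 17 methyl 4-[(1R,2R)-2-[(2R,3E,5Z,10S)-6-chloro-10-methyl-13-(trimethylsilyl)trideca-3,5-dien-12-yn-2-yl]cyclopropyl]butanoate
Product: 18 methyl 4-[(1R,2R)-2-[(2R,3E,5E,10S)-6,10-dimethyl-13-(trimethylsilyl)trideca-3,5-dien-12-yn-2-yl]cyclopropyl]butanoate
Conditions: Me2Zn (2 equiv), Pd(P(t-Bu)3)2 (5 mol %), THF, 50 °C
Reagents that add atoms: dimethylzinc, C[Zn]C
Why: Negishi coupling of the alkenyl chloride with the bulky, electron-rich Pd(P(t-Bu)3)2 catalyst should proceed with retention, so methyl takes the position cis to C9 and the (5E) trisubstituted alkene results.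

Step 16
Reactants: 18 methyl 4-[(1R,2R)-2-[(2R,3E,5E,10S)-6,10-dimethyl-13-(trimethylsilyl)trideca-3,5-dien-12-yn-2-yl]cyclopropyl]butanoate
Product: 19 methyl 4-[(1R,2R)-2-[(2R,3E,5E,10S)-13-bromo-6,10-dimethyltrideca-3,5-dien-12-yn-2-yl]cyclopropyl]butanoate
Conditions: NBS (1.2 equiv), AgNO3 (0.2 equiv), acetone, 0 °C → rt, dark
Reagents that add atoms: N-bromosuccinimide, O=C1CCC(=O)N1Br
Why: Silver-catalysed bromodesilylation, in which the silyl alkyne is activated as a silver acetylide that NBS brominates at carbon faster than it attacks the diene, gives the bromoalkyne in the last step so that it never meets a palladium catalyst.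

Compound list
1 | methyl hex-5-enoate | COC(=O)CCCC=C | starting material
2 | methyl (5E)-7-hydroxyhept-5-enoate | COC(=O)CCC/C=C/CO | intermediate
3 | methyl 4-[(1R,2R)-2-(hydroxymethyl)cyclopropyl]butanoate | COC(=O)CCC[C@@H]1C[C@H]1CO | intermediate
4 | methyl 4-[(1R,2R)-2-formylcyclopropyl]butanoate | COC(=O)CCC[C@@H]1C[C@H]1C=O | intermediate
5 | methyl 4-[(1R,2R)-2-[(1E)-3-oxoprop-1-en-1-yl]cyclopropyl]butanoate | COC(=O)CCC[C@@H]1C[C@H]1/C=C/C=O | intermediate
6 | methyl 4-[(1R,2R)-2-[(1E)-3-hydroxyprop-1-en-1-yl]cyclopropyl]butanoate | COC(=O)CCC[C@@H]1C[C@H]1/C=C/CO | intermediate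
7 | methyl 4-[(1R,2R)-2-[(1E)-3-bromoprop-1-en-1-yl]cyclopropyl]butanoate | COC(=O)CCC[C@@H]1C[C@H]1/C=C/CBr | intermediate
8 | methyl 4-[(1R,2R)-2-[(2R)-but-3-en-2-yl]cyclopropyl]butanoate | COC(=O)CCC[C@@H]1C[C@H]1[C@H](C)C=C | intermediate
9 | methyl 4-[(1R,2R)-2-[(2R,3E)-5-oxopent-3-en-2-yl]cyclopropyl]butanoate | COC(=O)CCC[C@@H]1C[C@H]1[C@H](C)/C=C/C=O | intermediate
10 | methyl 4-[(1R,2R)-2-[(2R,3E)-6,6-dichlorohexa-3,5-dien-2-yl]cyclopropyl]butanoate | COC(=O)CCC[C@@H]1C[C@H]1[C@H](C)/C=C/C=C(Cl)Cl | intermediate
11 | (S)-citronellal, (3S)-3,7-dimethyloct-6-enal | CC(C)=CCC[C@H](C)CC=O | starting material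
12 | (4S)-4,8-dimethylnon-7-en-1-yne | CC(C)=CCC[C@H](C)CC#C | intermediate
13 | trimethyl[(4S)-4,8-dimethylnon-7-en-1-yn-1-yl]silane | CC(C)=CCC[C@H](C)CC#C[Si](C)(C)C | intermediate
14 | (4S)-4-methyl-7-(trimethylsilyl)hept-6-yn-1-ol | OCCC[C@H](C)CC#C[Si](C)(C)C | intermediate
15 | [(4S)-7-bromo-4-methylhept-1-yn-1-yl]trimethylsilane | BrCCC[C@H](C)CC#C[Si](C)(C)C | intermediate
16 | bromo[(4S)-4-methyl-7-(trimethylsilyl)hept-6-yn-1-yl]zinc | Br[Zn]CCC[C@H](C)CC#C[Si](C)(C)C | intermediate
17 | methyl 4-[(1R,2R)-2-[(2R,3E,5Z,10S)-6-chloro-10-methyl-13-(trimethylsilyl)trideca-3,5-dien-12-yn-2-yl]cyclopropyl]butanoate | COC(=O)CCC[C@@H]1C[C@H]1[C@H](C)/C=C/C=C(\Cl)CCC[C@H](C)CC#C[Si](C)(C)C | intermediate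
18 | methyl 4-[(1R,2R)-2-[(2R,3E,5E,10S)-6,10-dimethyl-13-(trimethylsilyl)trideca-3,5-dien-12-yn-2-yl]cyclopropyl]butanoate | COC(=O)CCC[C@@H]1C[C@H]1[C@H](C)/C=C/C=C(\C)CCC[C@H](C)CC#C[Si](C)(C)C | intermediate
19 | methyl 4-[(1R,2R)-2-[(2R,3E,5E,10S)-13-bromo-6,10-dimethyltrideca-3,5-dien-12-yn-2-yl]cyclopropyl]butanoate | COC(=O)CCC[C@@H]1C[C@H]1[C@H](C)/C=C/C=C(\C)CCC[C@H](C)CC#CBr | target

Total step count: 16. Longest linear sequence: 12 steps (steps 1–9, then 14–16).

Steps most likely to fail

Step 14. The oxidative addition may not discriminate cleanly between the two C–Cl bonds, both chlorines may be substituted, or the alkylpalladium intermediate may undergo β-hydride elimination. The fallback forms the same C11–C12 bond from a stereodefined iodide and sets out from 8. Cross-metathesis with vinylboronic acid pinacol ester (second-generation Hoveyda–Grubbs catalyst) would give the (E)-alkenylboronic ester F1. Iododeboronation with retention (aqueous NaOH, then iodine, THF, 0 °C) would give the (E)-alkenyl iodide F2. Negishi coupling with prop-1-ynylzinc chloride (Pd(PPh3)4, THF) would give the methyl-capped enyne F3. Syn-hydrozirconation with Cp2Zr(H)Cl, which after equilibration should place zirconium on the methyl-bearing carbon, and iodinolysis would give the (3E,5E)-dienyl iodide F4. Stereoretentive Negishi coupling of F4 with the alkylzinc bromide 16 (Pd(PPh3)4, THF) comes back to the route at 18.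

Step 7. The cyclopropyl-activated allyl bromide may ionise or be substituted at the α-carbon (linear product), and the catalyst may not control the face well enough on the chiral substrate. The fallback replaces catalyst control by transfer of chirality from a carbinol centre and sets out from 4. Wittig reaction with 1-(triphenylphosphoranylidene)propan-2-one would give the (E)-enone F5. CBS reduction ((R)-2-methyl-CBS-oxazaborolidine, catecholborane, toluene, −78 °C) would give the (S)-allylic alcohol F6. Esterification with pyridine-2-carboxylic acid (DCC, DMAP) would give the picolinate F7. Copper-mediated anti-SN2' substitution with MeMgBr and CuBr·SMe2, which carries the C9 configuration over to C7, would give the (2R,3E)-pent-3-en-2-yl compound F8. Cross-metathesis of F8 with (E)-but-2-enal comes back to the route at 9.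

Step 8. Metathesis at the α-branched terminal alkene may be slow, and ruthenium hydride species formed on prolonged heating may move the double bond and so erode the C7 stereocentre. The fallback builds the enal by carbonyl olefination and sets out from 8. Ozonolysis (O3, CH2Cl2, −78 °C; then PPh3) would give the α-branched aldehyde F9, and Wittig olefination of F9 with (triphenylphosphoranylidene)acetaldehyde comes back to the route at 9.

Further compounds
F1 | step 14 | methyl 4-[(1R,2R)-2-[(2R,3E)-4-(4,4,5,5-tetramethyl-1,3,2-dioxaborolan-2-yl)but-3-en-2-yl]cyclopropyl]butanoate | COC(=O)CCC[C@@H]1C[C@H]1[C@H](C)/C=C/B1OC(C)(C)C(C)(C)O1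
F2 | step 14 | methyl 4-[(1R,2R)-2-[(2S,3E)-4-iodobut-3-en-2-yl]cyclopropyl]butanoate | COC(=O)CCC[C@@H]1C[C@H]1[C@H](C)/C=C/I
F3 | step 14 | methyl 4-[(1R,2R)-2-[(2R,3E)-hept-3-en-5-yn-2-yl]cyclopropyl]butanoate | COC(=O)CCC[C@@H]1C[C@H]1[C@H](C)/C=C/C#CC
F4 | step 14 | methyl 4-[(1R,2R)-2-[(2R,3E,5E)-6-iodohepta-3,5-dien-2-yl]cyclopropyl]butanoate | COC(=O)CCC[C@@H]1C[C@H]1[C@H](C)/C=C/C=C(\C)I
F5 | step 7 | methyl 4-[(1R,2R)-2-[(1E)-3-oxobut-1-en-1-yl]cyclopropyl]butanoate | COC(=O)CCC[C@@H]1C[C@H]1/C=C/C(C)=O
F6 | step 7 | methyl 4-[(1R,2R)-2-[(1E,3S)-3-hydroxybut-1-en-1-yl]cyclopropyl]butanoate | COC(=O)CCC[C@@H]1C[C@H]1/C=C/[C@H](C)O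
F7 | step 7 | methyl 4-[(1R,2R)-2-[(1E,3S)-3-(pyridine-2-carbonyloxy)but-1-en-1-yl]cyclopropyl]butanoate | COC(=O)CCC[C@@H]1C[C@H]1/C=C/[C@H](C)OC(=O)c1ccccn1
F8 | step 7 | methyl 4-[(1R,2R)-2-[(2R,3E)-pent-3-en-2-yl]cyclopropyl]butanoate | COC(=O)CCC[C@@H]1C[C@H]1[C@H](C)/C=C/C
F9 | step 8 | methyl 4-[(1R,2R)-2-[(2S)-1-oxopropan-2-yl]cyclopropyl]butanoate | COC(=O)CCC[C@@H]1C[C@H]1[C@H](C)C=O
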